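**Assumptions (one line each)**
- Commercial phytol is taken as (2E,7R,11R) with at least 95% E. The 7R and 11R centres of phytol become 4'R and 8'R of the target.
- 4-Fluoro-3-methylbenzaldehyde is commercial.
- 9-BBN, TBHP, Ms2O, NBS, mCPBA and the bases are ordinary catalogue reagents.

**Target check.** The SMILES is (2R,4'R,8'R)-δ-tocopherol: an 8-methylchroman-6-ol with a quaternary C2 bearing a methyl and the 4,8,12-trimethyltridecyl chain.

## Retrosynthesis
1. The 6-OH is unmasked at the end by Baeyer–Villiger/Dakin oxidation of a 6-formylchroman. The aldehyde also serves as the activating group for ring closure.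
2. The chroman O1–C8a bond is formed by intramolecular SNAr of a tertiary alkoxide onto an aryl fluoride para to the CHO. The quaternary C2 stereocentre already exists in the open-chain alcohol, so ring closure never touches it.
3. The C4–C4a bond comes from a B-alkyl Suzuki coupling of an aryl bromide with the 9-BBN adduct of (3R)-isophytol.
4. (3R)-Isophytol comes from Sharpless asymmetric epoxidation of phytol, which sets the future C2, followed by a mesylate/Zn–NaI reductive transposition to the tertiary allylic alcohol.
5. Only one ring, the chroman, is formed, and it is formed near the end. C4' and C8' come from phytol.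

## Route

**Step 1**
Reactants: 1, (2E,7R,11R)-phytol
Product: 2, [(2R,3R)-3-methyl-3-((4R,8R)-4,8,12-trimethyltridecyl)oxiran-2-yl]methanol
Conditions: Ti(OiPr)4 (10 mol%), D-(−)-DET (12 mol%), TBHP (2 equiv, decane), 3 Å MS, CH2Cl2, −20 °C
Reagents that add atoms: tert-butyl hydroperoxide, CC(C)(C)OO (supplies the epoxide O)
Why: Sharpless asymmetric epoxidation of the trisubstituted allylic alcohol. (−)-DET delivers O to one face and sets the quaternary C3 (future chroman C2) as R, analogous to (2R,3R) from (−)-DET with geraniol-type alcohols. The remote C7 and C11 centres do not interfere.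

**Step 2**
Reactants: 2
Product: 3, the primary mesylate of 2
Conditions: Ms2O, Et3N, CH2Cl2, −20 °C
Reagents that add atoms: methanesulfonic anhydride, CS(=O)(=O)OS(=O)(=O)C
Why: Selective sulfonylation of the primary OH. Ms2O is used instead of MsCl so that chloride does not open the acid-sensitive tertiary epoxide. No stereocentre is touched.

**Step 3**
Reactants: 3
Product: 4, (3R,7R,11R)-3,7,11,15-tetramethylhexadec-1-en-3-ol ((3R)-isophytol)
Conditions: NaI, activated Zn dust, DME, 80 °C
Reagents that add atoms: none
Why: Finkelstein displacement gives the epoxy iodide. Zn insertion and β-alkoxide elimination then open the epoxide (reductive epoxy-alcohol to allylic-alcohol transposition). The C3–O bond is never broken, so the quaternary configuration is retained. The priority order stays O > C2 > C4 > CH3, so the descriptor remains R.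

**Step 4**
Reactants: 5, 4-fluoro-3-methylbenzaldehyde
Product: 6, 3-bromo-4-fluoro-5-methylbenzaldehyde
Conditions: NBS, conc. H2SO4, 25 °C
Reagents that add atoms: N-bromosuccinimide, O=C1CCC(=O)N1Br
Why: Electrophilic bromination. In strong acid the protonated CHO is a powerful meta director and C3 is blocked by the methyl, so Br goes to C5, ortho to F and meta to CHO.

**Step 5**
Reactants: 4 and 6
Product: 7, 4-fluoro-3-[(3R,7R,11R)-3-hydroxy-3,7,11,15-tetramethylhexadecyl]-5-methylbenzaldehyde
Conditions: (a) 9-BBN (2.0 equiv), THF, 0 °C to rt; (b) add 6, PdCl2(dppf) (5 mol%), aq. K3PO4, THF, 65 °C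
Reagents that add atoms: none (the 9-BBN boron is lost as a boron by-product)
Why: Anti-Markovnikov hydroboration of the vinyl carbinol puts boron on C1. One equivalent of 9-BBN is consumed by the free OH, giving an O–B bond that is cleaved on work-up. The B-alkyl Suzuki coupling then forms the C(sp3)–C(sp2) bond. No stereocentre is altered, and the tertiary carbinol stays R.

**Step 6**
Reactants: 7
Product: 8, (2R)-2,8-dimethyl-2-[(4R,8R)-4,8,12-trimethyltridecyl]chromane-6-carbaldehyde
Conditions: KHMDS (1.3 equiv), THF/DMPU 4:1, 0 °C to 60 °C
Reagents that add atoms: none (HF is lost as KF)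
Why: Proposed new method: intramolecular SNAr of a tertiary alkoxide onto a 2,6-disubstituted aryl fluoride, giving the 2,2-disubstituted chroman with retention at the quaternary carbon. Mechanistically, 6-exo alkoxide attack at the ipso carbon para to CHO gives a Meisenheimer complex stabilised by the aldehyde, then F⁻ leaves. The closest known reaction is base-mediated cyclisation of 3-(2-fluoroaryl)propanols onto activated fluoroarenes to give chromans. The C–O bond at the stereocentre is not formed or broken in this step, so C2 stays R. The tertiary alkoxide cannot transfer hydride, so Cannizzaro-type side reactions are suppressed.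

**Step 7**
Reactants: 8
Product: 9, (2R)-2,8-dimethyl-2-[(4R,8R)-4,8,12-trimethyltridecyl]chroman-6-yl formate
Conditions: mCPBA (1.3 equiv), NaHCO3, CH2Cl2, 0 °C to rt
Reagents that add atoms: mCPBA, OOC(=O)c1cccc(Cl)c1 (supplies the inserted O)
Why: Baeyer–Villiger oxidation (Dakin-type). The arene is para-alkoxy and electron-rich, so aryl migration is strongly favoured and gives the aryl formate. No stereocentre is affected.

**Step 8**
Reactants: 9
Product: 10, (2R,4'R,8'R)-δ-tocopherol
Conditions: K2CO3, MeOH, degassed, 0 °C to rt, Ar; work up with aqueous ascorbic acid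
Reagents that add atoms: none (the formyl group leaves as methyl formate)
Why: Transesterification cleaves the formate to release the free phenol, and the ascorbate wash prevents quinone formation. All three stereocentres are unchanged: 2R comes from Step 1, 4'R and 8'R from phytol.

## Compound list
1 | (2E,7R,11R)-phytol | OC/C=C(\C)CCC[C@H](C)CCC[C@H](C)CCCC(C)C | starting material
2 | (2R,3R)-2,3-epoxyphytol | OC[C@H]1O[C@]1(C)CCC[C@H](C)CCC[C@H](C)CCCC(C)C | intermediate
3 | (2R,3R)-epoxyphytyl mesylate | CS(=O)(=O)OC[C@H]1O[C@]1(C)CCC[C@H](C)CCC[C@H](C)CCCC(C)C | intermediate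
4 | (3R,7R,11R)-isophytol | C=C[C@](C)(O)CCC[C@H](C)CCC[C@H](C)CCCC(C)C | intermediate
5 | 4-fluoro-3-methylbenzaldehyde | O=Cc1ccc(F)c(C)c1 | starting material
6 | 3-bromo-4-fluoro-5-methylbenzaldehyde | O=Cc1cc(C)c(F)c(Br)c1 | intermediate
7 | 4-fluoro-3-[(3R,7R,11R)-3-hydroxy-3,7,11,15-tetramethylhexadecyl]-5-methylbenzaldehyde | O=Cc1cc(C)c(F)c(CC[C@](C)(O)CCC[C@H](C)CCC[C@H](C)CCCC(C)C)c1 | intermediate
8 | (2R)-2,8-dimethyl-2-[(4R,8R)-4,8,12-trimethyltridecyl]chromane-6-carbaldehyde | Cc1cc(C=O)cc2c1O[C@](C)(CCC[C@H](C)CCC[C@H](C)CCCC(C)C)CC2 | intermediate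
9 | 6-formyloxy chroman (aryl formate of the target) | Cc1cc(OC=O)cc2c1O[C@](C)(CCC[C@H](C)CCC[C@H](C)CCCC(C)C)CC2 | intermediate
10 | (2R,4'R,8'R)-δ-tocopherol | Cc1cc(O)cc2c1O[C@](C)(CCC[C@H](C)CCC[C@H](C)CCCC(C)C)CC2 | target

## Totals
- Total steps: 8.
- Longest linear sequence: 7 (Steps 1, 2, 3, 5, 6, 7, 8 from phytol). Step 4 is a parallel branch.

## Three steps most likely to fail
1. **Step 6 (SNAr).** The fluoride is flanked by a methyl and the tether, and the alkoxide is tertiary.
   - Fallback: change the mechanism to Cu-catalysed Ullmann etherification (CuI/Me4-phenanthroline, Cs2CO3, toluene, 110 °C). Use 3-iodo-4-bromo-5-methylbenzaldehyde in Step 5, so Suzuki occurs at C–I and the C–Br is left for the intramolecular C–O coupling.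
2. **Step 5 (hydroboration/Suzuki).** Excess 9-BBN could reduce the CHO, and the free tertiary OH complicates the borane.
   - Fallback: from 4, go via Red-Al reduction of epoxy alcohol 2 to the 1,3-diol, selective Appel iodination of the primary OH, then Ni-catalysed cross-electrophile coupling with 6.
3. **Step 4 (regioselective bromination).** Me, F and CHO may compete in directing the bromine.
   - Fallback: Ir-catalysed sterically controlled C–H borylation of 5, followed by Cu(II)-mediated bromodeborylation.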